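**Retrosynthetic overview**

- Prinsepiol 20 ⇐ bis-silyl ether 19 ⇐ bis-lactol 18 ⇐ dihydroxy bis-lactone 17: the two OCH2 carbons C9 and C9' are carried as lactone carbonyls and taken down to CH2 at the end.
- Feature used: the carbinol carbons C8 and C8' are the ring-fusion atoms shared by ring 1 (C7–O–C9'–C8'–C8) and ring 2 (C7'–O–C9–C8–C8'). With C9 and C9' as C=O, each is an enolisable tertiary C–H, so 17 ⇐ 13 by forming the C8–OH and C8'–OH bonds on lactone enolates, with retention imposed by the cis ring fusion.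
- 13 ⇐ 12 ⇐ (R,R)-diacid 10: the C7–O and C7'–O bonds come from oxidative lactonisation through quinone methides; ring 1 closes first, ring 2 second (cis-fused, aryl groups exo).
- 10 ⇐ 8 ⇐ two molecules of 6: the C8–C8' bond comes from oxidative homocoupling of the enolate of an N-acyl oxazolidinone made from dihydroferulic acid 1 and auxiliary 4.

Key step: step 8

Remark: lignan numbering is used throughout (C7/C7' aryl-bearing carbons, C8/C8' ring-fusion carbons, C9/C9' the carbons between C8/C8' and the ring oxygens). The oxaziridine is used as the racemate, since the substrate alone controls the new centres. Step 3 joins two molecules of 6; the amounts in that step are given per molecule of 6.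

**Route**

Step 1
Reactants: 1 3-(4-hydroxy-3-methoxyphenyl)propanoic acid
Product: 3 3-(4-benzyloxy-3-methoxyphenyl)propanoic acid, via benzyl ester 2 (not isolated)
Conditions: BnBr (2.3 equiv), K2CO3, DMF, 60 °C; then NaOH, MeOH–H2O, 60 °C; HCl
Reagents that add atoms: benzyl bromide, BrCc1ccccc1
Why: Williamson O-benzylation of the phenoxide (the carboxylate is benzylated too), then saponification, which cleaves only the benzyl ester because the aryl benzyl ether is inert to hydroxide; no stereocenter is involved.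

Step 2
Reactants: 3 3-(4-benzyloxy-3-methoxyphenyl)propanoic acid; 4 (S)-4-benzyl-2-oxazolidinone
Product: 6 (S)-4-benzyl-3-[3-(4-benzyloxy-3-methoxyphenyl)propanoyl]oxazolidin-2-one, via mixed pivalic anhydride 5 (not isolated)
Conditions: PivCl, Et3N, THF, −20 °C; then LiCl, 4, −20 °C → rt
Reagents that add atoms: none
Why: N-acylation of the oxazolidinone auxiliary through the mixed pivalic anhydride, which the LiCl/Et3N-activated oxazolidinone attacks at the unhindered arylpropanoyl carbonyl; the auxiliary stereocenter is not touched.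

Step 3
Reactants: 6 (S)-4-benzyl-3-[3-(4-benzyloxy-3-methoxyphenyl)propanoyl]oxazolidin-2-one (two molecules, which become the two halves of 8)
Product: 8 (2R,3R)-2,3-bis(4-benzyloxy-3-methoxybenzyl)-1,4-bis[(S)-4-benzyl-2-oxooxazolidin-3-yl]butane-1,4-dione, via lithium enolate 7 (not isolated)
Conditions: LiN(iPr)2 (1.1 equiv per 6), THF, −78 °C; TiCl4 (1.1 equiv per 6), −78 → 0 °C
Reagents that add atoms: a second molecule of 6, (S)-4-benzyl-3-[3-(4-benzyloxy-3-methoxyphenyl)propanoyl]oxazolidin-2-one, COc1cc(CCC(=O)N2[C@@H](Cc3ccccc3)COC2=O)ccc1OCc1ccccc1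
Why: Oxidative enolate homocoupling of two molecules of 6: each is converted into the chelated (Z)-enolate 7, which is transmetalated to tetravalent titanium and oxidised by one electron (titanium leaves as trivalent titanium), so that the α-carbons of two enolate units join, each bonding on the face away from the C4 benzyl group of its own auxiliary; both new centres should therefore be R, giving the C2-symmetric (R,R)-dimer as the expected major isomer, to be separated from any R,S-isomer by chromatography.

Step 4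
Reactants: 8 (2R,3R)-bis-imide
Product: 9 (2R,3R)-2,3-bis(4-benzyloxy-3-methoxybenzyl)succinic acid
Conditions: LiOH, H2O2, THF–H2O, 0 °C; Na2SO3; HCl
Reagents that add atoms: hydrogen peroxide, OO
Why: LiOOH cleavage of N-acyl oxazolidinones: hydroperoxide attacks the exocyclic imide carbonyl selectively and is too weakly basic to epimerise the α-centres, and auxiliary 4 is recovered.

Step 5
Reactants: 9 (2R,3R)-2,3-bis(4-benzyloxy-3-methoxybenzyl)succinic acid
Product: 10 (2R,3R)-2,3-bis(4-hydroxy-3-methoxybenzyl)succinic acid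
Conditions: H2 (1 atm), 10% Pd/C, EtOAc–MeOH, rt
Reagents that add atoms: none
Why: Hydrogenolysis of aryl benzyl ethers over palladium; 9 has no other benzylic C–O bond and nothing else reducible, and the stereocenters are not involved.

Step 6
Reactants: 10 (2R,3R)-2,3-bis(4-hydroxy-3-methoxybenzyl)succinic acid
Product: 12 (1S,2S,5S,6S)-2,6-bis(4-hydroxy-3-methoxyphenyl)-3,7-dioxabicyclo[3.3.0]octane-4,8-dione (cis-fused; both aryl groups exo), via monolactone acid 11 (not isolated)
Conditions: DDQ (2.2 equiv), 1,4-dioxane, rt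
Reagents that add atoms: none
Why: Oxidative lactonisation: DDQ dehydrogenates each 4-hydroxy-3-methoxybenzyl group to a p-quinone methide, which the carboxyl group of the other half captures by 5-exo-trig addition (ring 1, then ring 2); the fixed (R,R) centres force a cis fusion, and each aryl group should take the exo position trans to the neighbouring ring carbon, both kinetically and, because addition to the quinone methide is reversible, thermodynamically.

Step 7
Reactants: 12 bis-lactone bisphenol
Product: 13 (1S,2S,5S,6S)-2,6-bis[4-(tert-butyldimethylsilyloxy)-3-methoxyphenyl]-3,7-dioxabicyclo[3.3.0]octane-4,8-dione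
Conditions: TBSCl, imidazole, DMF, 0 °C → rt
Reagents that add atoms: tert-butyldimethylsilyl chloride, CC(C)(C)[Si](C)(C)Cl
Why: Silylation of the phenols with TBSCl/imidazole, which removes the acidic OH groups and blocks phenoxide-driven opening of the benzylic lactone C–O bonds before the enolate step; no stereocenter is involved.

Step 8
Reactants: 13 (1S,2S,5S,6S)-2,6-bis[4-(tert-butyldimethylsilyloxy)-3-methoxyphenyl]-3,7-dioxabicyclo[3.3.0]octane-4,8-dione
Product: 17 (1S,2R,5S,6R)-1,5-dihydroxy-2,6-bis[4-(tert-butyldimethylsilyloxy)-3-methoxyphenyl]-3,7-dioxabicyclo[3.3.0]octane-4,8-dione, via potassium enolate 14 (not isolated), via monohydroxy potassium alkoxide 15 (not isolated), via dipotassium alkoxide enolate 16 (not isolated)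
Conditions: KN(SiMe3)2 (1.2 equiv), THF, −78 °C; 2-(phenylsulfonyl)-3-phenyloxaziridine (1.5 equiv); KN(SiMe3)2 (2.5 equiv); oxaziridine (2.5 equiv), −78 → −40 °C; AcOH
Reagents that add atoms: 2-(phenylsulfonyl)-3-phenyloxaziridine, O=S(=O)(c1ccccc1)N1OC1c1ccccc1
Why: KN(SiMe3)2 removes the ring-fusion proton at C8 to give a potassium enolate whose C8=C9 double bond is endocyclic in ring 2; the enolate carbon attacks the oxaziridine oxygen and the adduct collapses to the C8 alkoxide and the N-sulfonylimine, after which a second deprotonation at C8' and a second oxygen transfer complete the diol. This is the Davis oxidation, the established α-hydroxylation of ester and lactone enolates with N-sulfonyloxaziridines, applied twice in one flask with extra base in the second cycle to allow for its consumption by the sulfonylimine. No ring is closed or opened, so no mode of ring closure has to be met; two C–O bonds and two fully substituted stereocentres are formed. Each new centre is controlled by the ring fusion: a trans-fused bis-lactone of this bicyclo[3.3.0] type is prohibitively strained, so oxygen can only arrive on the convex face from which the proton left, and OH replaces H with retention at C8 and then at C8', while C7 and C7' are never deprotonated. The selectivity needed is oxygenation ahead of β-elimination of the C7–O (C7'–O) acyloxy group; that bond lies close to the plane of ring 1 and hence near the nodal plane of the enolate π-system at C8, so E1cB opening (the reverse of a 5-endo-trig closure) should be slow at −78 °C, and the silylated phenols cannot open the benzylic esters through quinone methides.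

Step 9
Reactants: 17 dihydroxy bis-lactone
Product: 18 (1S,2R,5S,6R)-2,6-bis[4-(tert-butyldimethylsilyloxy)-3-methoxyphenyl]-3,7-dioxabicyclo[3.3.0]octane-1,4,5,8-tetrol (bis-lactol; anomeric mixture at C4 and C8)
Conditions: iBu2AlH (6 equiv), CH2Cl2, −78 °C; aq. KNaC4H4O6 (potassium sodium tartrate)
Reagents that add atoms: none
Why: Half-reduction of lactones with iBu2AlH at −78 °C: the tetrahedral aluminium hemiacetalates persist until work-up and give the lactols, the first two equivalents being consumed by the tertiary hydroxyls; the anomeric centres form as mixtures, which does not matter because they become CH2 in the next step.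

Step 10
Reactants: 18 bis-lactol
Product: 19 (1S,2R,5S,6R)-2,6-bis[4-(tert-butyldimethylsilyloxy)-3-methoxyphenyl]-3,7-dioxabicyclo[3.3.0]octane-1,5-diol
Conditions: Et3SiH (10 equiv), BF3·OEt2 (4 equiv), CH2Cl2, −78 → −40 °C; aq. NaHCO3
Reagents that add atoms: none
Why: Ionic hydrogenation of lactols: BF3 ionises each hemiacetal to a cyclic oxocarbenium ion that takes hydride from Et3SiH, turning C9 and C9' into CH2 without creating a stereocenter; at low temperature the lactols should ionise much faster than the benzylic ring C–O bonds.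

Step 11
Reactants: 19 bis-silyl ether of prinsepiol
Product: 20 prinsepiol, (1S,2R,5S,6R)-2,6-bis(4-hydroxy-3-methoxyphenyl)-3,7-dioxabicyclo[3.3.0]octane-1,5-diol
Conditions: Bu4NF, AcOH, THF, 0 °C
Reagents that add atoms: none
Why: Fluoride cleavage of the aryl silyl ethers, driven by Si–F bond formation; the AcOH buffer keeps the phenoxides from opening the benzylic ethers, and no bond to a stereocenter is broken.

**Compound list**

1 | 3-(4-hydroxy-3-methoxyphenyl)propanoic acid (dihydroferulic acid) | COc1cc(CCC(=O)O)ccc1O | starting material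
2 | benzyl 3-(4-benzyloxy-3-methoxyphenyl)propanoate (not isolated) | COc1cc(CCC(=O)OCc2ccccc2)ccc1OCc1ccccc1 | intermediate
3 | 3-(4-benzyloxy-3-methoxyphenyl)propanoic acid | COc1cc(CCC(=O)O)ccc1OCc1ccccc1 | intermediate
4 | (S)-4-benzyl-2-oxazolidinone | O=C1N[C@@H](Cc2ccccc2)CO1 | starting material
5 | 3-(4-benzyloxy-3-methoxyphenyl)propanoic pivalic anhydride (not isolated) | COc1cc(CCC(=O)OC(=O)C(C)(C)C)ccc1OCc1ccccc1 | intermediate
6 | (S)-4-benzyl-3-[3-(4-benzyloxy-3-methoxyphenyl)propanoyl]oxazolidin-2-one | COc1cc(CCC(=O)N2[C@@H](Cc3ccccc3)COC2=O)ccc1OCc1ccccc1 | intermediate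
7 | lithium (Z)-enolate of 6 (not isolated) | COc1cc(C/C=C(\[O-])N2[C@@H](Cc3ccccc3)COC2=O)ccc1OCc1ccccc1.[Li+] | intermediate
8 | (2R,3R)-2,3-bis(4-benzyloxy-3-methoxybenzyl)-1,4-bis[(S)-4-benzyl-2-oxooxazolidin-3-yl]butane-1,4-dione | O=C1OC[C@H](Cc2ccccc2)N1C(=O)[C@H](Cc1ccc(OCc2ccccc2)c(OC)c1)[C@@H](Cc1ccc(OCc2ccccc2)c(OC)c1)C(=O)N1[C@@H](Cc2ccccc2)COC1=O | intermediate
9 | (2R,3R)-2,3-bis(4-benzyloxy-3-methoxybenzyl)succinic acid | OC(=O)[C@H](Cc1ccc(OCc2ccccc2)c(OC)c1)[C@@H](Cc1ccc(OCc2ccccc2)c(OC)c1)C(=O)O | intermediate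
10 | (2R,3R)-2,3-bis(4-hydroxy-3-methoxybenzyl)succinic acid | OC(=O)[C@H](Cc1ccc(O)c(OC)c1)[C@@H](Cc1ccc(O)c(OC)c1)C(=O)O | intermediate
11 | (2S,3S,4R)-2-(4-hydroxy-3-methoxyphenyl)-4-(4-hydroxy-3-methoxybenzyl)-5-oxotetrahydrofuran-3-carboxylic acid (monolactone acid; not isolated) | COc1cc([C@H]2OC(=O)[C@H](Cc3ccc(O)c(OC)c3)[C@@H]2C(=O)O)ccc1O | intermediate
12 | (1S,2S,5S,6S)-2,6-bis(4-hydroxy-3-methoxyphenyl)-3,7-dioxabicyclo[3.3.0]octane-4,8-dione (cis-fused, aryl groups exo) | COc1cc([C@H]2OC(=O)[C@@H]3[C@@H](c4ccc(O)c(OC)c4)OC(=O)[C@H]23)ccc1O | intermediate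
13 | (1S,2S,5S,6S)-2,6-bis[4-(tert-butyldimethylsilyloxy)-3-methoxyphenyl]-3,7-dioxabicyclo[3.3.0]octane-4,8-dione | COc1cc([C@H]2OC(=O)[C@@H]3[C@@H](c4ccc(O[Si](C)(C)C(C)(C)C)c(OC)c4)OC(=O)[C@H]23)ccc1O[Si](C)(C)C(C)(C)C | intermediate
14 | potassium enolate of 13 (C8=C9–OK in ring 2; not isolated) | COc1cc([C@H]2OC(=O)[C@@H]3[C@@H](c4ccc(O[Si](C)(C)C(C)(C)C)c(OC)c4)OC([O-])=C23)ccc1O[Si](C)(C)C(C)(C)C.[K+] | intermediate
15 | potassium C8-alkoxide of the monohydroxy bis-lactone (not isolated) | COc1cc([C@H]2OC(=O)[C@@H]3[C@@H](c4ccc(O[Si](C)(C)C(C)(C)C)c(OC)c4)OC(=O)[C@]23[O-])ccc1O[Si](C)(C)C(C)(C)C.[K+] | intermediate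
16 | dipotassium salt: C8 alkoxide, C8'=C9' enolate (not isolated) | COc1cc([C@H]2OC([O-])=C3[C@@H](c4ccc(O[Si](C)(C)C(C)(C)C)c(OC)c4)OC(=O)[C@]23[O-])ccc1O[Si](C)(C)C(C)(C)C.[K+].[K+] | intermediate
17 | (1S,2R,5S,6R)-1,5-dihydroxy-2,6-bis[4-(tert-butyldimethylsilyloxy)-3-methoxyphenyl]-3,7-dioxabicyclo[3.3.0]octane-4,8-dione | COc1cc([C@H]2OC(=O)[C@]3(O)[C@@H](c4ccc(O[Si](C)(C)C(C)(C)C)c(OC)c4)OC(=O)[C@]23O)ccc1O[Si](C)(C)C(C)(C)C | intermediate
18 | (1S,2R,5S,6R)-2,6-bis[4-(tert-butyldimethylsilyloxy)-3-methoxyphenyl]-3,7-dioxabicyclo[3.3.0]octane-1,4,5,8-tetrol (bis-lactol, anomeric mixture) | COc1cc([C@H]2OC(O)[C@]3(O)[C@@H](c4ccc(O[Si](C)(C)C(C)(C)C)c(OC)c4)OC(O)[C@]23O)ccc1O[Si](C)(C)C(C)(C)C | intermediate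
19 | (1S,2R,5S,6R)-2,6-bis[4-(tert-butyldimethylsilyloxy)-3-methoxyphenyl]-3,7-dioxabicyclo[3.3.0]octane-1,5-diol | COc1cc([C@H]2OC[C@]3(O)[C@@H](c4ccc(O[Si](C)(C)C(C)(C)C)c(OC)c4)OC[C@]23O)ccc1O[Si](C)(C)C(C)(C)C | intermediate
20 | prinsepiol, (1S,2R,5S,6R)-2,6-bis(4-hydroxy-3-methoxyphenyl)-3,7-dioxabicyclo[3.3.0]octane-1,5-diol | COc1cc([C@H]2OC[C@]3(O)[C@@H](c4ccc(O)c(OC)c4)OC[C@]23O)ccc1O | target

**Step count and risks**

Total step count: 11. Longest linear sequence: 11 steps (from 1; auxiliary 4 enters in step 2).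

The three steps most likely to fail are steps 8, 6 and 10.

1. Step 8 (double enolate hydroxylation). The ring-fusion enolate may open by β-elimination of the C7 acyloxy group before oxygen is delivered. Oxygen transfer on the convex face, next to the exo aryl group, may be slow. The second deprotonation, next to an alkoxide, may stall. The fallback sets out from 13 and comes back at 17, and replaces the free metal enolate by a neutral silyl ketene acetal oxidised with a small reagent. 13 is enolised with LiN(iPr)2 in the presence of Me3SiCl (THF, −78 °C), so that the enolate is silylated as it forms, giving the mono(silyl ketene acetal) F1. Rubottom oxidation with dimethyldioxirane (acetone–CH2Cl2, −78 °C) epoxidises the ketene acetal on the convex face, and silyl migration gives the C8-trimethylsilyloxy bis-lactone F2. The same two operations on the second lactone give the silyl ketene acetal F3 and then the 1,5-bis(trimethylsilyloxy) bis-lactone F4. Aqueous citric acid in THF removes both Me3Si groups to give 17.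

2. Step 6 (double oxidative lactonisation). The quinone methide may be lost to ring closure onto the second arene or to tautomerisation to the cinnamic acid before the carboxyl group adds, and the free phenols may be over-oxidised or coupled. The fallback sets out from 10 and comes back at 13, bypassing 12, by oxidising a phenol-protected substrate through a benzylic cation. 10 is persilylated (TBSCl, imidazole, DMF) to the bis(silyl ester) bis(silyl ether) F5, and the silyl esters are hydrolysed (AcOH–THF–H2O, rt) to the bis-silyl ether diacid F6. DDQ (dioxane–AcOH, 60 °C) then abstracts benzylic hydride from each 4-silyloxy-3-methoxybenzyl group, and the neighbouring carboxylic acid captures the cation (oxidative benzylic lactonisation of 4-arylbutanoic acids), giving 13 directly.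

3. Step 10 (lactol deoxygenation). BF3 may ionise the benzylic C7–O and C7'–O bonds, causing epimerisation at C7/C7' or reductive ring opening by the silane. The fallback sets out from 17 and comes back at 19, and forms the two ether rings by substitution at C9 and C9' with no Lewis acid and no hydride donor at the ionisable stage. LiBH4 (THF, 0 °C → rt) reduces both lactones to the hexaol F7. TsCl (2.2 equiv) in pyridine at 0 °C sulfonylates the two primary hydroxyls to give the bis-tosylate F8. On warming in pyridine, F8 should close both tetrahydrofuran rings by 5-exo-tet attack of the benzylic hydroxyls on the CH2OTs carbons (C7'–OH on C9, C7–OH on C9'), giving 19. No C–O bond at C7, C7', C8 or C8' is broken, so these centres cannot epimerise.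

**Further compounds**

F1 | step 8 | mono(trimethylsilyl ketene acetal) of 13 (C8=C9–OSiMe3) | COc1cc([C@H]2OC(=O)[C@@H]3[C@@H](c4ccc(O[Si](C)(C)C(C)(C)C)c(OC)c4)OC(O[Si](C)(C)C)=C23)ccc1O[Si](C)(C)C(C)(C)C
F2 | step 8 | C8-trimethylsilyloxy bis-lactone (mono-oxygenated 13) | COc1cc([C@H]2OC(=O)[C@@H]3[C@@H](c4ccc(O[Si](C)(C)C(C)(C)C)c(OC)c4)OC(=O)[C@]23O[Si](C)(C)C)ccc1O[Si](C)(C)C(C)(C)C
F3 | step 8 | trimethylsilyl ketene acetal of F2 (C8'=C9'–OSiMe3) | COc1cc([C@H]2OC(O[Si](C)(C)C)=C3[C@@H](c4ccc(O[Si](C)(C)C(C)(C)C)c(OC)c4)OC(=O)[C@]23O[Si](C)(C)C)ccc1O[Si](C)(C)C(C)(C)C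
F4 | step 8 | 1,5-bis(trimethylsilyloxy) derivative of 17 | COc1cc([C@H]2OC(=O)[C@]3(O[Si](C)(C)C)[C@@H](c4ccc(O[Si](C)(C)C(C)(C)C)c(OC)c4)OC(=O)[C@]23O[Si](C)(C)C)ccc1O[Si](C)(C)C(C)(C)C
F5 | step 6 | bis(tert-butyldimethylsilyl) (2R,3R)-2,3-bis[4-(tert-butyldimethylsilyloxy)-3-methoxybenzyl]succinate | CC(C)(C)[Si](C)(C)OC(=O)[C@H](Cc1ccc(O[Si](C)(C)C(C)(C)C)c(OC)c1)[C@@H](Cc1ccc(O[Si](C)(C)C(C)(C)C)c(OC)c1)C(=O)O[Si](C)(C)C(C)(C)C
F6 | step 6 | (2R,3R)-2,3-bis[4-(tert-butyldimethylsilyloxy)-3-methoxybenzyl]succinic acid | OC(=O)[C@H](Cc1ccc(O[Si](C)(C)C(C)(C)C)c(OC)c1)[C@@H](Cc1ccc(O[Si](C)(C)C(C)(C)C)c(OC)c1)C(=O)O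
F7 | step 10 | hexaol: 1,4-bis[4-(tert-butyldimethylsilyloxy)-3-methoxyphenyl]-2,3-bis(hydroxymethyl)butane-1,2,3,4-tetrol (configuration as in 17) | COc1cc([C@@H](O)[C@@](O)(CO)[C@](O)(CO)[C@H](O)c2ccc(O[Si](C)(C)C(C)(C)C)c(OC)c2)ccc1O[Si](C)(C)C(C)(C)C
F8 | step 10 | bis(primary p-toluenesulfonate) of F7 | COc1cc([C@@H](O)[C@@](O)(COS(=O)(=O)c2ccc(C)cc2)[C@](O)(COS(=O)(=O)c2ccc(C)cc2)[C@H](O)c2ccc(O[Si](C)(C)C(C)(C)C)c(OC)c2)ccc1O[Si](C)(C)C(C)(C)C
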